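**Plan**

The target is a 5-epi-labdane, (4S,5S,9S,10R,13R,14R): rings A and B are cis-fused, and H-5, C-19, C-20 and the C-9 chain lie on one face beside the C8=C17 methylene. This array at C4, C5, C9 and C10 can be written into one oxirane and two olefin geometries of an open chain.
Retrosynthesis cuts the C13–C14 oxirane, then C12–C13 (sp3–sp2), then C4–C5 and C9–C10 together (rings A and B), then C6–C7 between two acyclic fragments.
Forward: nerol gives the C1–C6/C19 epoxy allylic chloride and but-3-yn-1-ol the C7–C12 allylsilane chloride; an allylbarium coupling joins C6–C7; a Lewis acid closes ring A, then ring B; C3 is deoxygenated, C19 is oxidised to the methyl ester, and C12 is extended and epoxidised.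
Stereochemistry: C3/C4 come from Sharpless epoxidation of a (Z)-allylic alcohol, C5/C10 from the Z olefin of nerol, C9 from the allylsilane geometry (C11 cis to C7), and C13/C14 from a second Sharpless epoxidation.
The second epoxidation also turns any minor enantiomer left by the first into a diastereomer that can be separated.

Key step: step 13

Remark: labdane numbering is used for all intermediates; (trimethylsilyl)methylmagnesium chloride, the Still–Gennari phosphonate and a titrated THF solution of lithium biphenylide are treated as stock reagents.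

**Route**

Step 1
Reactants: 1 nerol
Product: 2 neryl chloride
Conditions: NCS, Me2S, CH2Cl2, −30 to 0 °C
Reagents that add atoms: N-chlorosuccinimide, O=C1CCC(=O)N1Cl
Why: Corey–Kim chlorination displaces the alkoxysulfonium ion of the primary allylic alcohol by chloride in an SN2 step without allylic transposition, so the Z olefin of nerol is kept.

Step 2
Reactants: 2 neryl chloride
Product: 3 (4Z)-6-chloro-4-methylhex-4-enal
Conditions: O3 (1 equiv), CH2Cl2, pyridine (cat), −78 °C; then Me2S
Reagents that add atoms: ozone, [O-][O+]=O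
Why: Chemoselective ozonolysis should cleave only the electron-rich terminal isopropylidene olefin, because the other olefin is deactivated inductively by the allylic chlorine.

Step 3
Reactants: 3 (4Z)-6-chloro-4-methylhex-4-enal
Product: 4 methyl (2Z,6Z)-8-chloro-2,6-dimethylocta-2,6-dienoate
Conditions: methyl 2-[bis(2,2,2-trifluoroethoxy)phosphoryl]propanoate, KHMDS, 18-crown-6, THF, −78 °C
Reagents that add atoms: methyl 2-[bis(2,2,2-trifluoroethoxy)phosphoryl]propanoate, COC(=O)C(C)P(=O)(OCC(F)(F)F)OCC(F)(F)F
Why: Still–Gennari olefination under dissociating conditions eliminates kinetically to the Z enoate, placing the ester carbon (later C19) cis to the chain, which is the geometry that makes C19 axial after cyclisation.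

Step 4
Reactants: 4 methyl (2Z,6Z)-8-chloro-2,6-dimethylocta-2,6-dienoate
Product: 5 (2Z,6Z)-8-chloro-2,6-dimethylocta-2,6-dien-1-ol
Conditions: DIBAL-H (2.2 equiv), CH2Cl2, −78 °C
Reagents that add atoms: none
Why: DIBAL-H 1,2-reduction of the conjugated ester gives the (Z)-allylic alcohol while the primary allylic chloride is inert at this temperature.

Step 5
Reactants: 5 (2Z,6Z)-8-chloro-2,6-dimethylocta-2,6-dien-1-ol
Product: 6 [(2R,3S)-3-[(3Z)-5-chloro-3-methylpent-3-en-1-yl]-2-methyloxiran-2-yl]methanol
Conditions: Ti(OiPr)4 (10 mol %), D-(−)-DET (12 mol %), TBHP, 4 Å MS, CH2Cl2, −20 °C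
Reagents that add atoms: tert-butyl hydroperoxide, CC(C)(C)OO
Why: Sharpless asymmetric epoxidation is directed by the allylic hydroxyl, so only the C3=C4 olefin reacts, and D-(−)-DET delivers oxygen by reagent control to the face that gives the (2R,3S)-oxirane (C3 S and C4 R in labdane numbering).

Step 6
Reactants: 6 epoxy alcohol
Product: 7 TBDPS ether of 6 (epoxy allylic chloride, C1–C6 and C19 fragment)
Conditions: TBDPSCl, imidazole, CH2Cl2, 0 °C
Reagents that add atoms: tert-butyl(chloro)diphenylsilane, CC(C)(C)[Si](Cl)(c1ccccc1)c1ccccc1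
Why: Silyl ether formation at the primary hydroxyl gives a bulky, weakly basic ether that survives the organometallic and Lewis-acid steps and cannot act as an internal nucleophile in the cyclisation.

Step 7
Reactants: 8 but-3-yn-1-ol
Product: 9 tert-butyl(but-3-yn-1-yloxy)diphenylsilane
Conditions: TBDPSCl, imidazole, CH2Cl2, rt
Reagents that add atoms: tert-butyl(chloro)diphenylsilane, CC(C)(C)[Si](Cl)(c1ccccc1)c1ccccc1
Why: Silyl ether formation masks the hydroxyl that becomes O12 so that acetylide, Grignard and barium chemistry can follow.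

Step 8
Reactants: 9 tert-butyl(but-3-yn-1-yloxy)diphenylsilane
Product: 10 5-[(tert-butyldiphenylsilyl)oxy]pent-2-yn-1-ol
Conditions: n-BuLi, THF, −78 °C; (CH2O)n, −78 °C to rt
Reagents that add atoms: formaldehyde (as paraformaldehyde), C=O
Why: Addition of the lithium acetylide to formaldehyde gives the propargylic alcohol whose carbinol carbon becomes C7.

Step 9
Reactants: 10 5-[(tert-butyldiphenylsilyl)oxy]pent-2-yn-1-ol
Product: 12 (2E)-5-[(tert-butyldiphenylsilyl)oxy]-2-iodopent-2-en-1-ol, via vinylmagnesium chloride 11 (not isolated)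
Conditions: i-BuMgCl (2.3 equiv), Cp2TiCl2 (5 mol %), Et2O, rt; then I2, THF, −78 to 0 °C
Reagents that add atoms: iodine, II
Why: Titanocene-catalysed hydromagnesiation of the propargylic alkoxide adds H and Mg syn with magnesium on the carbinol-bearing alkyne carbon, and iodinolysis with retention gives the vinyl iodide in which CH2OH (C7) is cis to the C11 chain.

Step 10
Reactants: 12 (2E)-5-[(tert-butyldiphenylsilyl)oxy]-2-iodopent-2-en-1-ol
Product: 13 (2E)-5-[(tert-butyldiphenylsilyl)oxy]-2-[(trimethylsilyl)methyl]pent-2-en-1-ol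
Conditions: TMSCH2MgCl (3 equiv), Pd(PPh3)4 (5 mol %), THF, 0 °C to rt
Reagents that add atoms: (trimethylsilyl)methylmagnesium chloride, C[Si](C)(C)C[Mg]Cl
Why: Kumada coupling proceeds with retention at the sp2 carbon and the Grignard reagent has no β-hydrogen, so the silylmethyl group takes the place of iodine (cis to H9) and C7 stays cis to C11.

Step 11
Reactants: 13 allylsilane alcohol
Product: 14 tert-butyl{[(3Z)-4-(chloromethyl)-5-(trimethylsilyl)pent-3-en-1-yl]oxy}diphenylsilane
Conditions: MsCl, LiCl, 2,4,6-collidine, DMF, 0 °C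
Reagents that add atoms: lithium chloride, [Li+].[Cl-]
Why: Mesylation followed by in situ SN2 displacement with chloride converts the primary allylic alcohol into the chloride under buffered conditions that spare the acid-sensitive allylsilane and the olefin geometry.

Step 12
Reactants: 14 allylsilane allylic chloride; 7 epoxy allylic chloride
Product: 16 (Z,E)-epoxy diene allylsilane (C6–C7 joined), via allylbarium chloride 15 (not isolated)
Conditions: BaI2, lithium biphenylide (2 equiv), THF, rt; 14, −78 °C; then 7, THF, −78 °C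
Reagents that add atoms: none
Why: In this allylbarium cross-coupling the reagent formed from 14 at −78 °C reacts at its unsubstituted α-carbon (C7) and displaces the chloride of 7 in an SN2 (α,α′) sense with retention of both olefin geometries, while the hindered trisubstituted oxirane is not attacked at this temperature.

Step 13
Reactants: 16 (Z,E)-epoxy diene allylsilane
Product: 17 cis-fused bicyclic alcohol (3-hydroxy 8(17)-ene, O12 and O19 as TBDPS ethers)
Conditions: MeAlCl2 (2.5 equiv), CH2Cl2, −78 °C; aq NaHCO3
Reagents that add atoms: none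
Why: MeAlCl2 activates the oxirane, C5 of the (Z)-C5=C10 olefin attacks C4 from the side opposite the departing oxygen, the C10 tertiary cation is captured by C9 of the allylsilane, and the β-silyl cation at C8 loses the silyl group to leave the C8=C17 methylene. This is a Lewis-acid epoxy-polyene cyclisation with allylsilane termination that follows the Stork–Eschenmoser antiperiplanar course. Ring A closes 6-endo (C5 onto C4) and ring B closes 6-endo (C9 onto C10), each through a chair. C3 keeps the oxirane configuration; C4 is inverted, so the silyloxymethyl group (cis to the chain on the oxirane) becomes axial and syn to the C3 hydroxyl; C5 and C10 follow from anti addition across the Z olefin, which puts H5 and C20 cis and gives the cis fusion; C9 follows from the allylsilane geometry, C11 cis to C7 placing the chain axial on ring B and cis to C20. The step needs the chair–chair fold to beat boat closure of ring B, proton loss from the C10 cation and hydride shift at the oxirane; the single oxirane enantiomer fixes the absolute sense, the two olefin geometries fix the relative configuration, the nucleophilic allylsilane shortens the life of the C10 cation and directs elimination to C17 only, and the bulky TBDPS ethers keep O19 and O12 from trapping cations.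

Step 14
Reactants: 17 cis-fused bicyclic alcohol
Product: 18 3-O-(imidazol-1-ylthiocarbonyl) derivative of 17
Conditions: 1,1'-thiocarbonyldiimidazole, DMAP (cat), toluene, 80 °C
Reagents that add atoms: 1,1'-thiocarbonyldiimidazole, S=C(n1ccnc1)n1ccnc1
Why: Thioacylation of the only free hydroxyl under neutral conditions gives the Barton–McCombie substrate and avoids the 1,3-silyl migration that an alkoxide-based xanthate synthesis could cause.

Step 15
Reactants: 18 thiocarbonylimidazolide
Product: 19 3-deoxy bis-TBDPS ether
Conditions: Bu3SnH, AIBN (cat), toluene, 110 °C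
Reagents that add atoms: none
Why: Barton–McCombie deoxygenation (stannyl radical addition to C=S, β-scission to the secondary C3 radical, hydrogen transfer from Bu3SnH) removes the C3 oxygen without creating a stereocentre.

Step 16
Reactants: 19 3-deoxy bis-TBDPS ether
Product: 20 12,19-diol
Conditions: TBAF (3 equiv), THF, rt to 50 °C
Reagents that add atoms: none
Why: Fluoride-mediated desilylation, driven by the strong Si–F bond, frees both O12 and O19.

Step 17
Reactants: 20 12,19-diol
Product: 21 12-iodo-19-ol
Conditions: PPh3 (1.1 equiv), I2 (1.1 equiv), imidazole, CH2Cl2, 0 °C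
Reagents that add atoms: iodine, II
Why: Appel-type iodination needs SN2 displacement of an alkoxyphosphonium ion, which is feasible at the unhindered C12 carbinol but not at the neopentyl, axial C19 carbinol, so the two hydroxyls are differentiated.

Step 18
Reactants: 21 12-iodo-19-ol
Product: 22 12-iodo-19-al
Conditions: Dess–Martin periodinane, CH2Cl2, rt
Reagents that add atoms: none
Why: Dess–Martin oxidation converts the neopentyl primary alcohol into the aldehyde under near-neutral conditions that leave the alkyl iodide and the exocyclic olefin untouched.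

Step 19
Reactants: 22 12-iodo-19-al
Product: 23 12-iodo-19-oic acid
Conditions: NaClO2, NaH2PO4, 2-methylbut-2-ene, t-BuOH/H2O, rt
Reagents that add atoms: sodium chlorite, [Na+].[O-]Cl=O
Why: Pinnick oxidation with an olefin scavenger for hypochlorite takes the hindered aldehyde to the acid without affecting the 8(17)-olefin or the iodide.

Step 20
Reactants: 23 12-iodo-19-oic acid
Product: 24 methyl 12-iodo-13,14,15,16-tetranor-5-epi-labd-8(17)-en-19-oate
Conditions: TMSCHN2, MeOH/toluene, 0 °C
Reagents that add atoms: (trimethylsilyl)diazomethane, C[Si](C)(C)C=[N+]=[N-]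
Why: Esterification with trimethylsilyldiazomethane methylates the carboxylate oxygen after proton transfer, so the hindered carbonyl carbon need not be attacked and the primary iodide is left alone.

Step 21
Reactants: 25 ethyl acetoacetate
Product: 26 ethyl (2E)-3-{[(trifluoromethyl)sulfonyl]oxy}but-2-enoate
Conditions: Tf2O, aq Me4NOH, hexanes, 5 °C
Reagents that add atoms: trifluoromethanesulfonic anhydride, O=S(=O)(OS(=O)(=O)C(F)(F)F)C(F)(F)F
Why: O-Triflation of the β-keto ester enolate under biphasic conditions with a non-chelating tetramethylammonium counter-ion gives the E enol triflate, with the triflate trans to the ester.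

Step 22
Reactants: 24 methyl 12-iodo ester; 26 ethyl (2E)-3-(triflyloxy)but-2-enoate
Product: 28 15-ethyl 19-methyl (13E)-5-epi-labda-8(17),13-diene-15,19-dioate, via alkylzinc iodide 27 (not isolated)
Conditions: Zn dust, LiCl, THF, 40 °C; then 26, Pd(PPh3)4 (5 mol %), THF, rt
Reagents that add atoms: none
Why: In this Negishi coupling zinc inserts into the primary C–I bond and the ester-tolerant alkylzinc couples with the enol triflate with retention at the sp2 carbon, so C12 ends trans to the ester (13E), which is also the more stable geometry.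

Step 23
Reactants: 28 diester
Product: 29 methyl (13E)-15-hydroxy-5-epi-labda-8(17),13-dien-19-oate
Conditions: DIBAL-H (2.2 equiv), CH2Cl2, −78 °C
Reagents that add atoms: none
Why: Chemoselective DIBAL-H reduction should take the unhindered conjugated ethyl ester to the allylic alcohol much faster than the C19 methyl ester, which is axial on a quaternary carbon.

Step 24
Reactants: 29 allylic alcohol
Product: 30 methyl (13R,14R)-13,14-epoxy-15-hydroxy-5-epi-labd-8(17)-en-19-oate (target)
Conditions: Ti(OiPr)4 (10 mol %), D-(−)-DET (12 mol %), TBHP, 4 Å MS, CH2Cl2, −20 °C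
Reagents that add atoms: tert-butyl hydroperoxide, CC(C)(C)OO
Why: Sharpless asymmetric epoxidation of this geraniol-type (E)-allylic alcohol with D-(−)-DET gives the (13R,14R)-oxirane by reagent control, and the hydroxyl direction keeps the 8(17)-olefin from being epoxidised.

**Compound list**

1 | nerol, (2Z)-3,7-dimethylocta-2,6-dien-1-ol | CC(C)=CCC/C(C)=C\CO | starting material
2 | neryl chloride, (2Z)-1-chloro-3,7-dimethylocta-2,6-diene | CC(C)=CCC/C(C)=C\CCl | intermediate
3 | (4Z)-6-chloro-4-methylhex-4-enal | O=CCC/C(C)=C\CCl | intermediate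
4 | methyl (2Z,6Z)-8-chloro-2,6-dimethylocta-2,6-dienoate | COC(=O)/C(C)=C\CC/C(C)=C\CCl | intermediate
5 | (2Z,6Z)-8-chloro-2,6-dimethylocta-2,6-dien-1-ol | OC/C(C)=C\CC/C(C)=C\CCl | intermediate
6 | [(2R,3S)-3-[(3Z)-5-chloro-3-methylpent-3-en-1-yl]-2-methyloxiran-2-yl]methanol | ClC/C=C(C)\CC[C@@H]1O[C@]1(C)CO | intermediate
7 | tert-butyl{[(2R,3S)-3-[(3Z)-5-chloro-3-methylpent-3-en-1-yl]-2-methyloxiran-2-yl]methoxy}diphenylsilane | ClC/C=C(C)\CC[C@@H]1O[C@]1(C)CO[Si](c1ccccc1)(c1ccccc1)C(C)(C)C | intermediate
8 | but-3-yn-1-ol | C#CCCO | starting material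
9 | tert-butyl(but-3-yn-1-yloxy)diphenylsilane | C#CCCO[Si](c1ccccc1)(c1ccccc1)C(C)(C)C | intermediate
10 | 5-[(tert-butyldiphenylsilyl)oxy]pent-2-yn-1-ol | OCC#CCCO[Si](c1ccccc1)(c1ccccc1)C(C)(C)C | intermediate
11 | vinylmagnesium chloride of 10 as its chloromagnesium alkoxide, Mg on C2 and cis to H3 (not isolated) | Cl[Mg]OC/C([Mg]Cl)=C\CCO[Si](c1ccccc1)(c1ccccc1)C(C)(C)C | intermediate
12 | (2E)-5-[(tert-butyldiphenylsilyl)oxy]-2-iodopent-2-en-1-ol (CH2OH cis to C4) | OC/C(I)=C\CCO[Si](c1ccccc1)(c1ccccc1)C(C)(C)C | intermediate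
13 | (2E)-5-[(tert-butyldiphenylsilyl)oxy]-2-[(trimethylsilyl)methyl]pent-2-en-1-ol (CH2OH cis to C4) | OC/C(C[Si](C)(C)C)=C\CCO[Si](c1ccccc1)(c1ccccc1)C(C)(C)C | intermediate
14 | tert-butyl{[(3Z)-4-(chloromethyl)-5-(trimethylsilyl)pent-3-en-1-yl]oxy}diphenylsilane | ClC/C(C[Si](C)(C)C)=C\CCO[Si](c1ccccc1)(c1ccccc1)C(C)(C)C | intermediate
15 | allylbarium chloride from 14, barium on C7 (not isolated) | Cl[Ba]C/C(C[Si](C)(C)C)=C\CCO[Si](c1ccccc1)(c1ccccc1)C(C)(C)C | intermediate
16 | tert-butyl{[(2R,3S)-3-[(3Z,7E)-10-[(tert-butyldiphenylsilyl)oxy]-3-methyl-7-[(trimethylsilyl)methyl]deca-3,7-dien-1-yl]-2-methyloxiran-2-yl]methoxy}diphenylsilane (C5=C10 Z; C7 cis to C11) | C[Si](C)(C)C/C(CC/C=C(C)\CC[C@@H]1O[C@]1(C)CO[Si](c2ccccc2)(c2ccccc2)C(C)(C)C)=C/CCO[Si](c1ccccc1)(c1ccccc1)C(C)(C)C | intermediate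
17 | (3S,4S,5S,9S,10R)-12,19-bis[(tert-butyldiphenylsilyl)oxy]-13,14,15,16-tetranor-5-epi-labd-8(17)-en-3-ol (cis-fused; 3-OH, H-5, C-19, C-20 and C-11 on one face) | C=C1CC[C@H]2[C@](C)(CC[C@H](O)[C@]2(C)CO[Si](c3ccccc3)(c3ccccc3)C(C)(C)C)[C@H]1CCO[Si](c1ccccc1)(c1ccccc1)C(C)(C)C | intermediate
18 | 3-O-(1H-imidazol-1-ylcarbonothioyl) derivative of 17 | C=C1CC[C@H]2[C@](C)(CC[C@H](OC(=S)n3ccnc3)[C@]2(C)CO[Si](c3ccccc3)(c3ccccc3)C(C)(C)C)[C@H]1CCO[Si](c1ccccc1)(c1ccccc1)C(C)(C)C | intermediate
19 | (4S,5S,9S,10R)-12,19-bis[(tert-butyldiphenylsilyl)oxy]-13,14,15,16-tetranor-5-epi-labd-8(17)-ene | C=C1CC[C@H]2[C@](C)(CCC[C@]2(C)CO[Si](c3ccccc3)(c3ccccc3)C(C)(C)C)[C@H]1CCO[Si](c1ccccc1)(c1ccccc1)C(C)(C)C | intermediate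
20 | (4S,5S,9S,10R)-13,14,15,16-tetranor-5-epi-labd-8(17)-ene-12,19-diol | C=C1CC[C@H]2[C@](C)(CCC[C@]2(C)CO)[C@H]1CCO | intermediate
21 | (4S,5S,9S,10R)-12-iodo-13,14,15,16-tetranor-5-epi-labd-8(17)-en-19-ol | C=C1CC[C@H]2[C@](C)(CCC[C@]2(C)CO)[C@H]1CCI | intermediate
22 | (4S,5S,9S,10R)-12-iodo-13,14,15,16-tetranor-5-epi-labd-8(17)-en-19-al | C=C1CC[C@H]2[C@](C)(CCC[C@]2(C)C=O)[C@H]1CCI | intermediate
23 | (4S,5S,9S,10R)-12-iodo-13,14,15,16-tetranor-5-epi-labd-8(17)-en-19-oic acid | C=C1CC[C@H]2[C@](C)(CCC[C@]2(C)C(=O)O)[C@H]1CCI | intermediate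
24 | methyl (4S,5S,9S,10R)-12-iodo-13,14,15,16-tetranor-5-epi-labd-8(17)-en-19-oate | C=C1CC[C@H]2[C@](C)(CCC[C@]2(C)C(=O)OC)[C@H]1CCI | intermediate
25 | ethyl acetoacetate | CCOC(=O)CC(C)=O | starting material
26 | ethyl (2E)-3-{[(trifluoromethyl)sulfonyl]oxy}but-2-enoate | CCOC(=O)/C=C(C)/OS(=O)(=O)C(F)(F)F | intermediate
27 | alkylzinc iodide from 24, zinc on C12 (not isolated) | C=C1CC[C@H]2[C@](C)(CCC[C@]2(C)C(=O)OC)[C@H]1CC[Zn]I | intermediate
28 | 15-ethyl 19-methyl (13E)-5-epi-labda-8(17),13-diene-15,19-dioate | C=C1CC[C@H]2[C@](C)(CCC[C@]2(C)C(=O)OC)[C@H]1CC/C(C)=C/C(=O)OCC | intermediate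
29 | methyl (13E)-15-hydroxy-5-epi-labda-8(17),13-dien-19-oate | C=C1CC[C@H]2[C@](C)(CCC[C@]2(C)C(=O)OC)[C@H]1CC/C(C)=C/CO | intermediate
30 | methyl (4S,5S,9S,10R,13R,14R)-13,14-epoxy-15-hydroxy-5-epi-labd-8(17)-en-19-oate, CNP0175926.1 | C=C1CC[C@H]2[C@](C)(CCC[C@]2(C)C(=O)OC)[C@H]1CC[C@@]1(C)O[C@@H]1CO | target

**Step count and risks**

Total number of steps: 24 (C1–C6/C19 fragment 6, C7–C12 fragment 5, coupling 1, key step 1, end game 11 including the one-step enol triflate).
Longest linear sequence: 18 steps (steps 1–6, 12–20, 22–24).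

Step 13 (key step). The cascade may stop after ring A through proton loss from the C10 cation, because the Z olefin forces the C6 chain axial in the chair. Ring B may also close through a boat (wrong configuration at C9), or the activated oxirane may undergo a 1,2-hydride shift before the olefin engages. The fallback forms the two bonds in two separate cationic events. Setting out from 16, BF3·OEt2 with 2,6-di-tert-butyl-4-methylpyridine in Et2O at −78 °C should close ring A only and let the cation lose a proton, giving the monocyclic ring-A alcohol with an exocyclic C10=C20 methylene F1 with the allylsilane intact. Mukaiyama hydration of the 1,1-disubstituted olefin (Co(acac)2, PhSiH3, O2, i-PrOH) should then give the C10 tertiary alcohol F2. Ionisation of F2 with SnCl4 in CH2Cl2 at −78 °C regenerates the C10 cation without protic acid, and the allylsilane closes ring B in an intramolecular Hosomi–Sakurai-type alkylation, which comes back to the route at 17. In F2 the C6 chain is held axial by allylic strain and by the quaternary C4, so C9 can only bond equatorially on ring A and the cis fusion should be retained.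

Step 12 (allylbarium coupling). The allylic chloride may homocouple while the barium reagent is formed, the reagent may react through its γ-carbon (C9), or the C8=C9 geometry may be lost by metallotropic shift if the reagent warms. The fallback is a sulfone coupling. Setting out from 7, sodium benzenesulfinate in DMF should give the allylic phenyl sulfone F3. KHMDS is added at −78 °C to a THF solution of F3 and 14, so that the sulfonyl carbanion is alkylated at C6 before it can open the oxirane, giving the alkylated sulfone F4. Buffered sodium amalgam (Na2HPO4, MeOH/THF, −20 °C) then removes the sulfonyl group and comes back to the route at 16. The point to watch in this variant is retention of the Z geometry at C5=C10 during the reductive step.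

Step 23 (chemoselective ester reduction). Hydride may also attack the C19 methyl ester, or the enoate may be reduced incompletely if less reagent is used. The fallback brings in the side chain at the alcohol oxidation level, so no ester reduction is needed. But-2-yn-1-ol is silylated (TBSCl, imidazole) to the silyl ether F5. Hydrozirconation with excess Cp2Zr(H)Cl (THF, 50 °C, zirconium on the methyl-bearing carbon after equilibration) and iodination give the (E)-vinyl iodide F6. Setting out from 24, the alkylzinc 27 is coupled with F6 (Pd(PPh3)4, THF) to the silyl ether F7, and TBAF comes back to the route at 29.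

Further compounds
F1 | step 13 | (3S,4S,5S) ring-A alcohol with exocyclic C10=C20 methylene, allylsilane and both TBDPS ethers intact | C=C1CC[C@H](O)[C@](C)(CO[Si](c2ccccc2)(c2ccccc2)C(C)(C)C)[C@H]1CC/C(C[Si](C)(C)C)=C\CCO[Si](c1ccccc1)(c1ccccc1)C(C)(C)C
F2 | step 13 | C10 tertiary alcohol from F1 (either C10 epimer) | CC1(O)CC[C@H](O)[C@](C)(CO[Si](c2ccccc2)(c2ccccc2)C(C)(C)C)[C@H]1CC/C(C[Si](C)(C)C)=C\CCO[Si](c1ccccc1)(c1ccccc1)C(C)(C)C
F3 | step 12 | (Z)-allylic phenyl sulfone from 7, sulfonyl on C6 | O=S(=O)(C/C=C(C)\CC[C@@H]1O[C@]1(C)CO[Si](c1ccccc1)(c1ccccc1)C(C)(C)C)c1ccccc1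
F4 | step 12 | C6-phenylsulfonyl derivative of 16 (either C6 epimer) | C[Si](C)(C)C/C(CC(/C=C(C)\CC[C@@H]1O[C@]1(C)CO[Si](c2ccccc2)(c2ccccc2)C(C)(C)C)S(=O)(=O)c2ccccc2)=C/CCO[Si](c1ccccc1)(c1ccccc1)C(C)(C)C
F5 | step 23 | tert-butyl(but-2-yn-1-yloxy)dimethylsilane | CC#CCO[Si](C)(C)C(C)(C)C
F6 | step 23 | tert-butyl{[(2E)-3-iodobut-2-en-1-yl]oxy}dimethylsilane | C/C(I)=C\CO[Si](C)(C)C(C)(C)C
F7 | step 23 | 15-O-TBS ether of 29 | C=C1CC[C@H]2[C@](C)(CCC[C@]2(C)C(=O)OC)[C@H]1CC/C(C)=C/CO[Si](C)(C)C(C)(C)C
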